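**Retrosynthetic overview**
1. Target ⇐ ketal hydrolysis and C7-ketone reduction (last step) ⇐ side chain from a C9 aldehyde by acetone aldol and vinyl Grignard addition.
2. C9 aldehyde ⇐ spiro-epoxide (1,2-hydride shift). The δ-lactone ⇐ key ring expansion: ozonolytic Criegee rearrangement (carbon-to-oxygen 1,2-shift) of a methylidene bicyclo[3.2.1]octanone.
3. Bicyclo[3.2.1]octane ⇐ palladium-catalysed ketone α-alkenylation by a 2-bromoallyl group on a fully substituted cyclohexanone.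
4. Cyclohexenone ⇐ proposed enantioselective Mukaiyama–Michael addition of an isobutyrate silyl ketene acetal to the quinone monoketal of o-cresol, then two enolate alkylations.
5. Ring order: carbocycle (from the arene) → two-carbon bridge (cyclopentane) → ring-expanded δ-lactone.

Assumption: benzyl isobutyrate is used as the commercial, benzyl-protected form of isobutyric acid; the facial sense of the step-3 catalyst is assigned by analogy with its cyclohexenone complexes, and the mirror-image catalyst would be used if it proved opposite.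

**Step 1**
Reactants: 1 o-cresol (2-methylphenol)
Product: 2 4,4-dimethoxy-2-methylcyclohexa-2,5-dien-1-one
Conditions: PhI(OAc)2 (2.2 equiv), MeOH, 0 °C to rt
Reagents that add atoms: methanol, CO
Why: Hypervalent-iodine oxidative dearomatisation (para-methoxylation, then a second oxidation to the quinone monoketal) turns the arene into the future carbocycle with both ring oxygens in place; no stereocentre is formed.

**Step 2**
Reactants: 3 benzyl isobutyrate (benzyl 2-methylpropanoate)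
Product: 4 {[1-(benzyloxy)-2-methylprop-1-en-1-yl]oxy}trimethylsilane
Conditions: LiN(i-Pr)2, THF, −78 °C; Me3SiCl, −78 °C to rt; distillation
Reagents that add atoms: chlorotrimethylsilane, C[Si](C)(C)Cl
Why: O-silylation of the lithium ester enolate gives the silyl ketene acetal; there is no stereo issue because the alkene carbon carries two methyl groups.

**Step 3**
Reactants: 2 4,4-dimethoxy-2-methylcyclohexa-2,5-dien-1-one; 4 {[1-(benzyloxy)-2-methylprop-1-en-1-yl]oxy}trimethylsilane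
Product: 6 benzyl 2-[(1S,2R)-6,6-dimethoxy-2,4-dimethyl-3-oxocyclohex-4-en-1-yl]-2-methylpropanoate, via silyl enol ether 5 (not isolated)
Conditions: (S)-B-(2-methylphenyl)-diphenylprolinol oxazaborolidine·HNTf2 (20 mol %), Ph3PO (25 mol %), toluene, −40 °C; then MeLi, THF, 0 °C; then MeI, DMPU, −78 to 0 °C
Reagents that add atoms: iodomethane, CI
Why: Proposed new method: the triflimide-activated chiral oxazaborolidinium ion binds the dienone carbonyl (lone pair syn to the methyl-free α-CH, as in its known enone complexes), so the unsubstituted, more electrophilic enone arm is activated and one of its faces is shielded by the aryl group; the silyl ketene acetal adds 1,4 to that arm next to the ketal and sets the (S) centre, silyl transfer gives 5, MeLi frees the lithium enolate and MeI methylates it trans to the new group; the closest known reaction type is the oxazaborolidinium-catalysed enantioselective Mukaiyama–Michael addition of this class of silyl ketene acetal to cyclohexenone, here extended to a cross-conjugated quinone monoketal.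

**Step 4**
Reactants: 6 benzyl 2-[(1S,2R)-6,6-dimethoxy-2,4-dimethyl-3-oxocyclohex-4-en-1-yl]-2-methylpropanoate; 7 2,3-dibromopropene
Product: 8 benzyl 2-[(1S,2R)-2-(2-bromoprop-2-en-1-yl)-6,6-dimethoxy-2,4-dimethyl-3-oxocyclohex-4-en-1-yl]-2-methylpropanoate
Conditions: LiN(i-Pr)2, THF, −78 °C; 7, DMPU, −78 to −20 °C
Reagents that add atoms: none
Why: Enolate alkylation at the only enolisable position (the enone blocks the other α-side); the allylic bromide enters anti to the bulky neighbouring CMe2CO2Bn group, so the quaternary centre carries the bromoallyl group trans and the methyl cis to it.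

**Step 5**
Reactants: 8 benzyl 2-[(1S,2R)-2-(2-bromoprop-2-en-1-yl)-6,6-dimethoxy-2,4-dimethyl-3-oxocyclohex-4-en-1-yl]-2-methylpropanoate
Product: 9 benzyl 2-[(1S,2R)-2-(2-bromoprop-2-en-1-yl)-6,6-dimethoxy-2,4-dimethyl-3-oxocyclohexyl]-2-methylpropanoate (both C4 epimers)
Conditions: LiBH(s-Bu)3, THF, −78 °C; then H2O
Reagents that add atoms: none
Why: Conjugate (1,4) hydride reduction of the β-unsubstituted α-methyl enone leaves vinyl bromide, ester and ketal untouched; the new C4 centre is irrelevant because it is re-enolised in step 6.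

**Step 6**
Reactants: 9 benzyl 2-[(1S,2R)-2-(2-bromoprop-2-en-1-yl)-6,6-dimethoxy-2,4-dimethyl-3-oxocyclohexyl]-2-methylpropanoate (both C4 epimers)
Product: 10 benzyl 2-[(1R,2S,5R)-3,3-dimethoxy-1,5-dimethyl-6-methylidene-8-oxobicyclo[3.2.1]octan-2-yl]-2-methylpropanoate
Conditions: Pd(PPh3)4 (10 mol %), KOt-Bu (1.5 equiv), THF, 65 °C
Reagents that add atoms: none
Why: Palladium-catalysed intramolecular ketone α-alkenylation (enolate/vinyl bromide coupling) closes the two-carbon bridge at the only enolisable carbon; the bridge can only form cis across the ring, so the second methyl-bearing bridgehead is fixed by the first.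

**Step 7**
Reactants: 10 benzyl 2-[(1R,2S,5R)-3,3-dimethoxy-1,5-dimethyl-6-methylidene-8-oxobicyclo[3.2.1]octan-2-yl]-2-methylpropanoate
Product: 11 benzyl 2-[(1R,2S,5R,8S)-3,3-dimethoxy-1,5-dimethyl-6-methylidenespiro[bicyclo[3.2.1]octane-8,2'-oxiran]-2-yl]-2-methylpropanoate
Conditions: Me3SI, n-BuLi, THF, −10 °C to rt
Reagents that add atoms: trimethylsulfonium iodide, C[S+](C)C.[I-]
Why: Corey–Chaykovsky epoxidation of the only ketone; the small ylide attacks the bridging carbonyl from the side of the two-carbon bridge because the other face is blocked by the axial CMe2CO2Bn group, so the oxirane CH2 lies syn to the two-carbon bridge and the oxirane O syn to the three-carbon bridge.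

**Step 8**
Reactants: 11 benzyl 2-[(1R,2S,5R,8S)-3,3-dimethoxy-1,5-dimethyl-6-methylidenespiro[bicyclo[3.2.1]octane-8,2'-oxiran]-2-yl]-2-methylpropanoate
Product: 13 benzyl 2-[(1S,5R,6S,9R)-7,7-dimethoxy-1,5-dimethyl-3-oxospiro[2-oxabicyclo[3.3.1]nonane-9,2'-oxiran]-6-yl]-2-methylpropanoate, via methoxy hydroperoxide 12 (not isolated)
Conditions: O3, CH2Cl2/MeOH (4:1), NaHCO3, −78 °C; then Ac2O, Et3N, DMAP (cat.), 0 °C to rt
Reagents that add atoms: ozone, [O-][O+]=O; methanol, CO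
Why: Ozonolysis in methanol gives the α-methoxy hydroperoxide 12, whose acetylation triggers a Criegee rearrangement (a Baeyer–Villiger-type 1,2-shift from carbon to oxygen); the tertiary bridgehead migrates with retention, which expands the cyclopentane to the δ-lactone and sets the tertiary C–O stereocentre.

**Step 9**
Reactants: 13 benzyl 2-[(1S,5R,6S,9R)-7,7-dimethoxy-1,5-dimethyl-3-oxospiro[2-oxabicyclo[3.3.1]nonane-9,2'-oxiran]-6-yl]-2-methylpropanoate
Product: 14 benzyl 2-[(1S,5S,6S,9S)-9-formyl-7,7-dimethoxy-1,5-dimethyl-3-oxo-2-oxabicyclo[3.3.1]nonan-6-yl]-2-methylpropanoate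
Conditions: MeAl(OC6H2-4-Br-2,6-t-Bu2)2 (20 mol %), CH2Cl2, −78 to −40 °C
Reagents that add atoms: none
Why: Meinwald rearrangement: the bulky aluminium Lewis acid opens the epoxide at the tertiary carbon with a concerted 1,2-hydride shift and inversion there, so H ends syn to the lactone bridge and CHO syn to the carbocyclic bridge, as C9 of the target requires.

**Step 10**
Reactants: 14 benzyl 2-[(1S,5S,6S,9S)-9-formyl-7,7-dimethoxy-1,5-dimethyl-3-oxo-2-oxabicyclo[3.3.1]nonan-6-yl]-2-methylpropanoate; 15 acetone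
Product: 16 benzyl 2-[(1S,5S,6S,9R)-9-[(1S)-1-hydroxy-3-oxobutyl]-7,7-dimethoxy-1,5-dimethyl-3-oxo-2-oxabicyclo[3.3.1]nonan-6-yl]-2-methylpropanoate
Conditions: D-proline (30 mol %), 15/DMSO (1:4), rt
Reagents that add atoms: none
Why: Proline-catalysed enamine aldol (List–Barbas type): D-proline delivers the (S)-carbinol, in line with substrate bias (attack on the aldehyde face away from the CMe2CO2Bn flank); the near-neutral conditions avoid enolisation of the hindered aldehyde and β-elimination of the lactone oxygen.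

**Step 11**
Reactants: 16 benzyl 2-[(1S,5S,6S,9R)-9-[(1S)-1-hydroxy-3-oxobutyl]-7,7-dimethoxy-1,5-dimethyl-3-oxo-2-oxabicyclo[3.3.1]nonan-6-yl]-2-methylpropanoate
Product: 17 2-[(1S,5S,6S,9R)-9-[(1S)-1-hydroxy-3-oxobutyl]-7,7-dimethoxy-1,5-dimethyl-3-oxo-2-oxabicyclo[3.3.1]nonan-6-yl]-2-methylpropanoic acid
Conditions: H2 (1 atm), Pd/C (10 wt %), EtOAc, rt
Reagents that add atoms: none
Why: Hydrogenolysis of the benzyl ester at a stage with no alkene present; ketal, lactone and ketone are inert.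

**Step 12**
Reactants: 17 2-[(1S,5S,6S,9R)-9-[(1S)-1-hydroxy-3-oxobutyl]-7,7-dimethoxy-1,5-dimethyl-3-oxo-2-oxabicyclo[3.3.1]nonan-6-yl]-2-methylpropanoic acid; 18 vinylmagnesium bromide
Product: 19 2-[(1S,5S,6S,9R)-9-[(1S,3S)-1,3-dihydroxy-3-methylpent-4-en-1-yl]-7,7-dimethoxy-1,5-dimethyl-3-oxo-2-oxabicyclo[3.3.1]nonan-6-yl]-2-methylpropanoic acid
Conditions: CH2=CHMgBr (4.5 equiv), THF, −78 °C; then H2O, citric acid to pH 4
Reagents that add atoms: none
Why: Chelation-controlled Grignard 1,2-addition: the magnesium alkoxide of the β-hydroxy ketone forms a six-membered chelate and vinyl adds axially to give the (3S) tertiary alcohol; the carboxylate is inert and the hindered lactone survives at −78 °C.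

**Step 13**
Reactants: 19 2-[(1S,5S,6S,9R)-9-[(1S,3S)-1,3-dihydroxy-3-methylpent-4-en-1-yl]-7,7-dimethoxy-1,5-dimethyl-3-oxo-2-oxabicyclo[3.3.1]nonan-6-yl]-2-methylpropanoic acid
Product: 21 2-[(1S,5R,6S,7R,9R)-9-[(1S,3S)-1,3-dihydroxy-3-methylpent-4-en-1-yl]-7-hydroxy-1,5-dimethyl-3-oxo-2-oxabicyclo[3.3.1]nonan-6-yl]-2-methylpropanoic acid (target), via ketone 20 (not isolated)
Conditions: AcOH/H2O (4:1), rt; evaporate; then NaBH(OAc)3, MeCN/AcOH (1:1), −20 °C
Reagents that add atoms: water, O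
Why: Mild acid ketal hydrolysis unmasks the ketone, which is reduced at once under acidic conditions (no β-elimination of the lactone oxygen) by acyloxyborohydride; hydride comes from the face opposite the lactone bridge, which is also the face of the carboxyl and side-chain hydroxyl that can carry the boron, giving the (7R) alcohol trans to the CMe2CO2H group.

**Compound list**
1 | o-cresol (2-methylphenol) | Cc1ccccc1O | starting material
2 | 4,4-dimethoxy-2-methylcyclohexa-2,5-dien-1-one | COC1(OC)C=CC(=O)C(C)=C1 | intermediate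
3 | benzyl isobutyrate (benzyl 2-methylpropanoate) | CC(C)C(=O)OCc1ccccc1 | starting material
4 | {[1-(benzyloxy)-2-methylprop-1-en-1-yl]oxy}trimethylsilane | CC(C)=C(OCc1ccccc1)O[Si](C)(C)C | intermediate
5 | benzyl 2-[(1S)-6,6-dimethoxy-4-methyl-3-(trimethylsilyloxy)cyclohexa-2,4-dien-1-yl]-2-methylpropanoate | CC(C)(C(=O)OCc1ccccc1)[C@@H]1C=C(O[Si](C)(C)C)C(C)=CC1(OC)OC | intermediate (not isolated)
6 | benzyl 2-[(1S,2R)-6,6-dimethoxy-2,4-dimethyl-3-oxocyclohex-4-en-1-yl]-2-methylpropanoate | CC(C)(C(=O)OCc1ccccc1)[C@@H]1[C@@H](C)C(=O)C(C)=CC1(OC)OC | intermediate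
7 | 2,3-dibromopropene | BrCC(Br)=C | starting material
8 | benzyl 2-[(1S,2R)-2-(2-bromoprop-2-en-1-yl)-6,6-dimethoxy-2,4-dimethyl-3-oxocyclohex-4-en-1-yl]-2-methylpropanoate | CC(C)(C(=O)OCc1ccccc1)[C@@H]1[C@@](C)(CC(Br)=C)C(=O)C(C)=CC1(OC)OC | intermediate
9 | benzyl 2-[(1S,2R)-2-(2-bromoprop-2-en-1-yl)-6,6-dimethoxy-2,4-dimethyl-3-oxocyclohexyl]-2-methylpropanoate (both C4 epimers; C4 left open in the SMILES) | CC(C)(C(=O)OCc1ccccc1)[C@@H]1[C@@](C)(CC(Br)=C)C(=O)C(C)CC1(OC)OC | intermediate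
10 | benzyl 2-[(1R,2S,5R)-3,3-dimethoxy-1,5-dimethyl-6-methylidene-8-oxobicyclo[3.2.1]octan-2-yl]-2-methylpropanoate | CC(C)(C(=O)OCc1ccccc1)[C@@H]1[C@@]2(C)CC(=C)[C@@](C)(CC1(OC)OC)C2=O | intermediate
11 | benzyl 2-[(1R,2S,5R,8S)-3,3-dimethoxy-1,5-dimethyl-6-methylidenespiro[bicyclo[3.2.1]octane-8,2'-oxiran]-2-yl]-2-methylpropanoate (oxirane CH2 on the side of the two-carbon bridge) | CC(C)(C(=O)OCc1ccccc1)[C@@H]1[C@@]2(C)CC(=C)[C@@](C)(CC1(OC)OC)[C@]23CO3 | intermediate
12 | benzyl 2-[(1R,2S,5S,8S)-6-hydroperoxy-3,3,6-trimethoxy-1,5-dimethylspiro[bicyclo[3.2.1]octane-8,2'-oxiran]-2-yl]-2-methylpropanoate (hydroperoxy carbon unassigned) | CC(C)(C(=O)OCc1ccccc1)[C@@H]1[C@@]2(C)CC(OC)(OO)[C@@](C)(CC1(OC)OC)[C@]23CO3 | intermediate (not isolated)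
13 | benzyl 2-[(1S,5R,6S,9R)-7,7-dimethoxy-1,5-dimethyl-3-oxospiro[2-oxabicyclo[3.3.1]nonane-9,2'-oxiran]-6-yl]-2-methylpropanoate (oxirane CH2 on the side of the lactone bridge) | CC(C)(C(=O)OCc1ccccc1)[C@@H]1[C@@]2(C)CC(=O)O[C@@](C)(CC1(OC)OC)[C@]23CO3 | intermediate
14 | benzyl 2-[(1S,5S,6S,9S)-9-formyl-7,7-dimethoxy-1,5-dimethyl-3-oxo-2-oxabicyclo[3.3.1]nonan-6-yl]-2-methylpropanoate | CC(C)(C(=O)OCc1ccccc1)[C@@H]1[C@@]2(C)CC(=O)O[C@@](C)(CC1(OC)OC)[C@H]2C=O | intermediate
15 | acetone | CC(C)=O | starting material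
16 | benzyl 2-[(1S,5S,6S,9R)-9-[(1S)-1-hydroxy-3-oxobutyl]-7,7-dimethoxy-1,5-dimethyl-3-oxo-2-oxabicyclo[3.3.1]nonan-6-yl]-2-methylpropanoate | CC(=O)C[C@H](O)[C@H]1[C@]2(C)CC(=O)O[C@@]1(C)CC(OC)(OC)[C@@H]2C(C)(C)C(=O)OCc1ccccc1 | intermediate
17 | 2-[(1S,5S,6S,9R)-9-[(1S)-1-hydroxy-3-oxobutyl]-7,7-dimethoxy-1,5-dimethyl-3-oxo-2-oxabicyclo[3.3.1]nonan-6-yl]-2-methylpropanoic acid | CC(=O)C[C@H](O)[C@H]1[C@]2(C)CC(=O)O[C@@]1(C)CC(OC)(OC)[C@@H]2C(C)(C)C(=O)O | intermediate
18 | vinylmagnesium bromide | C=C[Mg]Br | starting material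
19 | 2-[(1S,5S,6S,9R)-9-[(1S,3S)-1,3-dihydroxy-3-methylpent-4-en-1-yl]-7,7-dimethoxy-1,5-dimethyl-3-oxo-2-oxabicyclo[3.3.1]nonan-6-yl]-2-methylpropanoic acid | C=C[C@@](C)(O)C[C@H](O)[C@H]1[C@]2(C)CC(=O)O[C@@]1(C)CC(OC)(OC)[C@@H]2C(C)(C)C(=O)O | intermediate
20 | 2-[(1S,5S,6S,9R)-9-[(1S,3S)-1,3-dihydroxy-3-methylpent-4-en-1-yl]-1,5-dimethyl-3,7-dioxo-2-oxabicyclo[3.3.1]nonan-6-yl]-2-methylpropanoic acid | C=C[C@@](C)(O)C[C@H](O)[C@H]1[C@]2(C)CC(=O)O[C@@]1(C)CC(=O)[C@@H]2C(C)(C)C(=O)O | intermediate (not isolated)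
21 | 2-[(1S,5R,6S,7R,9R)-9-[(1S,3S)-1,3-dihydroxy-3-methylpent-4-en-1-yl]-7-hydroxy-1,5-dimethyl-3-oxo-2-oxabicyclo[3.3.1]nonan-6-yl]-2-methylpropanoic acid | C=C[C@@](C)(O)C[C@H](O)[C@H]1[C@]2(C)CC(=O)O[C@@]1(C)C[C@@H](O)[C@@H]2C(C)(C)C(=O)O | target

**Step count and risk**
Total steps: 13. Longest linear sequence: 12 (steps 1 and 3–13 from o-cresol; step 2 is a one-step side branch).

Most likely to fail:

Step 3 (the proposed new enantioselective Mukaiyama–Michael addition; the ketal may ionise or the selectivity may be low). The fallback uses known chemistry, sets out from 2 and comes back at 6. Isobutyric acid with LiN(i-Pr)2 (2 equiv) and Me3SiCl gives 2-methyl-1,1-bis(trimethylsilyloxy)prop-1-ene F1. A racemic Lewis-base-catalysed Mukaiyama–Michael addition of it to 2 (Bu4NOAc cat., DMF) and aqueous work-up give rac-2-(6,6-dimethoxy-4-methyl-3-oxocyclohex-4-en-1-yl)-2-methylpropanoic acid F2. Classical resolution with 1-phenylethylamine (enantiomer chosen to crystallise the (1S) acid) gives the crystalline salt 1-phenylethylammonium 2-[(1S)-6,6-dimethoxy-4-methyl-3-oxocyclohex-4-en-1-yl]-2-methylpropanoate F3. Acidification frees 2-[(1S)-6,6-dimethoxy-4-methyl-3-oxocyclohex-4-en-1-yl]-2-methylpropanoic acid F4. BnBr/K2CO3 gives benzyl 2-[(1S)-6,6-dimethoxy-4-methyl-3-oxocyclohex-4-en-1-yl]-2-methylpropanoate F5. LiN(i-Pr)2 then MeI methylates it to 6.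

Step 6 (cross-ring palladium α-alkenylation that forges a strained two-carbon bridge and a quaternary centre). The fallback sets out from 6 and comes back at 10. Alkylation of 6 with propargyl bromide (LiN(i-Pr)2, DMPU) gives benzyl 2-[(1S,2R)-6,6-dimethoxy-2,4-dimethyl-3-oxo-2-(prop-2-yn-1-yl)cyclohex-4-en-1-yl]-2-methylpropanoate F6. Conjugate reduction with LiBH(s-Bu)3 and trapping with t-BuMe2SiOTf give benzyl 2-[(1S,2R)-3-(tert-butyldimethylsilyloxy)-6,6-dimethoxy-2,4-dimethyl-2-(prop-2-yn-1-yl)cyclohex-3-en-1-yl]-2-methylpropanoate F7. A 5-exo-dig carbocyclisation of the silyl enol ether onto the alkyne catalysed by monovalent gold (Ph3PAuCl/AgBF4, 5 mol %, CH2Cl2/MeOH 10:1) then gives 10.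

Step 9 (Meinwald rearrangement: the hydride must shift with inversion, and the ketal must survive the Lewis acid). The fallback sets out from 13 and comes back at 14. Reductive epoxide opening with trivalent titanium (Cp2TiCl2, Zn, 1,4-cyclohexadiene, THF) gives the tertiary radical, which takes a hydrogen atom on the open face next to the lactone bridge. This gives benzyl 2-[(1S,5S,6S,9R)-9-(hydroxymethyl)-7,7-dimethoxy-1,5-dimethyl-3-oxo-2-oxabicyclo[3.3.1]nonan-6-yl]-2-methylpropanoate F8. Dess–Martin oxidation of it gives 14.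

**Further compounds**
F1 | step 3 | 2-methyl-1,1-bis(trimethylsilyloxy)prop-1-ene | CC(C)=C(O[Si](C)(C)C)O[Si](C)(C)C
F2 | step 3 | rac-2-(6,6-dimethoxy-4-methyl-3-oxocyclohex-4-en-1-yl)-2-methylpropanoic acid | COC1(OC)C=C(C)C(=O)CC1C(C)(C)C(=O)O
F3 | step 3 | 1-phenylethylammonium 2-[(1S)-6,6-dimethoxy-4-methyl-3-oxocyclohex-4-en-1-yl]-2-methylpropanoate (hand of the amine not drawn) | COC1(OC)C=C(C)C(=O)C[C@H]1C(C)(C)C(=O)[O-].CC([NH3+])c1ccccc1
F4 | step 3 | 2-[(1S)-6,6-dimethoxy-4-methyl-3-oxocyclohex-4-en-1-yl]-2-methylpropanoic acid | COC1(OC)C=C(C)C(=O)C[C@H]1C(C)(C)C(=O)O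
F5 | step 3 | benzyl 2-[(1S)-6,6-dimethoxy-4-methyl-3-oxocyclohex-4-en-1-yl]-2-methylpropanoate | COC1(OC)C=C(C)C(=O)C[C@H]1C(C)(C)C(=O)OCc1ccccc1
F6 | step 6 | benzyl 2-[(1S,2R)-6,6-dimethoxy-2,4-dimethyl-3-oxo-2-(prop-2-yn-1-yl)cyclohex-4-en-1-yl]-2-methylpropanoate | CC(C)(C(=O)OCc1ccccc1)[C@@H]1[C@@](C)(CC#C)C(=O)C(C)=CC1(OC)OC
F7 | step 6 | benzyl 2-[(1S,2R)-3-(tert-butyldimethylsilyloxy)-6,6-dimethoxy-2,4-dimethyl-2-(prop-2-yn-1-yl)cyclohex-3-en-1-yl]-2-methylpropanoate | CC(C)(C(=O)OCc1ccccc1)[C@@H]1[C@@](C)(CC#C)C(O[Si](C)(C)C(C)(C)C)=C(C)CC1(OC)OC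
F8 | step 9 | benzyl 2-[(1S,5S,6S,9R)-9-(hydroxymethyl)-7,7-dimethoxy-1,5-dimethyl-3-oxo-2-oxabicyclo[3.3.1]nonan-6-yl]-2-methylpropanoate | CC(C)(C(=O)OCc1ccccc1)[C@@H]1[C@@]2(C)CC(=O)O[C@@](C)(CC1(OC)OC)[C@H]2CO
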